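**Plan**

- Retrosynthetic cuts, in order: the isobutyrate C–O bond; C8–C17 (carbonylation of a C8 enol triflate); C12–C13 (B-alkyl Suzuki coupling); C1–C10 (radical closure of ring A); C9–C11 (epoxide opening); C4–C5 (Ireland–Claisen rearrangement).
- Forward: ring B is 2-methylcyclohex-2-enone. A Claisen shift builds the quaternary C4 and C5, the enone is converted into C8–OH / C9-vinyl / C10–OH, ring A then closes onto ring B, and the side chain and the acid follow.
- Enabling feature: C10 is the only fully substituted carbon of ring B and carries a methyl group, so a tertiary alcohol at C10 is a latent tertiary radical. A 3-oxo group turns C1 into the β-carbon of a vinyl ketone on the C5 chain, so a 6-endo radical conjugate addition closes C1–C10.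
- Helpers: the C3 carbonyl (removed by Wolff–Kishner reduction), the C10 hydroxyl (lost in the key step) and the C8 hydroxyl (later the ketone that brings in C17).
- Stereochemistry: C5 comes from chirality transfer from a CBS-derived carbinol; C9 from anti opening of an epoxide (it is also the thermodynamic epimer at the ketone stage); C10 is set in the key step, trans to H5.

Key step: step 9

Remark: atoms are named by labdane numbering (ring B = C5–C10; ring A = C1–C5 plus C10; C17 = carboxyl carbon; C11–C16 = side chain). The C8 carbinol is carried as a mixture of epimers from step 7 to step 15, where it becomes the ketone.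

Step 1
Reactants: 1 2-methylcyclohex-2-en-1-one
Product: 2 (1S)-2-methylcyclohex-2-en-1-ol
Conditions: (R)-Me-CBS (10 mol %), BH3·SMe2, THF, −20 °C; MeOH
Reagents that add atoms: none
Why: CBS reduction; the oxazaborolidine tells the α-substituted alkenyl flank of the ketone from the methylene flank and should set the (S) carbinol, the source of all later absolute stereochemistry.

Step 2
Reactants: 2 (1S)-2-methylcyclohex-2-en-1-ol
Product: 3 (1S)-2-methylcyclohex-2-en-1-yl 2-methylpropanoate
Conditions: i-PrCOCl, pyridine, DMAP (cat.), CH2Cl2, 0 °C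
Reagents that add atoms: 2-methylpropanoyl chloride CC(C)C(Cl)=O
Why: Plain acylation of a secondary allylic alcohol; the stereocenter is not touched.

Step 3
Reactants: 3 (1S)-2-methylcyclohex-2-en-1-yl 2-methylpropanoate
Product: 6 2-methyl-2-[(1R)-2-methylcyclohex-2-en-1-yl]propanoic acid, via silyl ketene acetal 4 (not isolated), via trimethylsilyl ester 5 (not isolated)
Conditions: LDA, THF, −78 °C; Me3SiCl; then 65 °C; aq. HCl
Reagents that add atoms: none
Why: Ireland–Claisen rearrangement; the [3,3] shift is suprafacial on the ring, so the C9–O bond is traded for the C4–C5 bond on the same face, which sets C5 and the quaternary C4 and moves the alkene to C9=C10.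

Step 4
Reactants: 6 2-methyl-2-[(1R)-2-methylcyclohex-2-en-1-yl]propanoic acid
Product: 8 N-methoxy-N,2-dimethyl-2-[(1R)-2-methylcyclohex-2-en-1-yl]propanamide, via acid chloride 7 (not isolated)
Conditions: (COCl)2, DMF (cat.), CH2Cl2; MeNH(OMe)·HCl, pyridine, 0 °C to rt
Reagents that add atoms: N,O-dimethylhydroxylamine hydrochloride CNOC.Cl
Why: Weinreb amide formation through the acid chloride, the usual way for a neopentyl acid; the amide should survive the next three steps and later gives the vinyl ketone.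

Step 5
Reactants: 8 N-methoxy-N,2-dimethyl-2-[(1R)-2-methylcyclohex-2-en-1-yl]propanamide
Product: 9 N-methoxy-N,2-dimethyl-2-[(1R)-2-methyl-4-oxocyclohex-2-en-1-yl]propanamide
Conditions: CrO3, 3,5-dimethylpyrazole, CH2Cl2, −20 °C
Reagents that add atoms: chromium trioxide O=[Cr](=O)=O
Why: Allylic oxidation; C8 is the only allylic methylene of the ring (C5 is a hindered methine), so the conjugated 3-methyl enone with the C8 carbonyl should form.

Step 6
Reactants: 9 N-methoxy-N,2-dimethyl-2-[(1R)-2-methyl-4-oxocyclohex-2-en-1-yl]propanamide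
Product: 10 N-methoxy-N,2-dimethyl-2-[(1S,2S,6S)-1-methyl-5-oxo-7-oxabicyclo[4.1.0]heptan-2-yl]propanamide
Conditions: 30% H2O2, NaOH (cat.), MeOH, 0 °C
Reagents that add atoms: hydrogen peroxide OO
Why: Weitz–Scheffer epoxidation; hydroperoxide should add to C10 on the ring face opposite the bulky C5 substituent, which places the C9–C10 epoxide anti to it.

Step 7
Reactants: 10 N-methoxy-N,2-dimethyl-2-[(1S,2S,6S)-1-methyl-5-oxo-7-oxabicyclo[4.1.0]heptan-2-yl]propanamide
Product: 11 2-[(1S,2S,6R)-5-hydroxy-1-methyl-7-oxabicyclo[4.1.0]heptan-2-yl]-N-methoxy-N,2-dimethylpropanamide (both C8 carbinol epimers)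
Conditions: NaBH4, MeOH, 0 °C
Reagents that add atoms: none
Why: Borohydride reduction of the ketone beside the amide; the new carbinol center is left uncontrolled because it becomes a ketone again in step 15.

Step 8
Reactants: 11 2-[(1S,2S,6R)-5-hydroxy-1-methyl-7-oxabicyclo[4.1.0]heptan-2-yl]-N-methoxy-N,2-dimethylpropanamide
Product: 12 4-[(1S,2S,3S)-3-ethenyl-2,4-dihydroxy-2-methylcyclohexyl]-4-methylpent-1-en-3-one (both C8 carbinol epimers)
Conditions: CH2=CHMgBr (5 equiv), CuI (10 mol %), THF, −30 °C to rt; aq. NH4Cl, 0 °C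
Reagents that add atoms: vinylmagnesium bromide C=C[Mg]Br
Why: Copper-catalysed Grignard opening of the epoxide, trans-diaxial at the less substituted C9, should put the vinyl group anti to the C10 oxygen and so cis to the C5 substituent, while the same reagent turns the Weinreb amide into the vinyl ketone (Weinreb ketone synthesis).

Step 9
Reactants: 12 4-[(1S,2S,3S)-3-ethenyl-2,4-dihydroxy-2-methylcyclohexyl]-4-methylpent-1-en-3-one
Product: 13 (4aS,5R,8aR)-5-ethenyl-6-hydroxy-1,1,4a-trimethyloctahydronaphthalen-2(1H)-one (both C8 carbinol epimers)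
Conditions: Cp*TiCl3 (10 mol %), Zn, Et3SiCl, THF, 40 °C; then 1 M HCl
Reagents that add atoms: none
Why: Low-valent titanium binds the tertiary C10 hydroxyl of 12 and the C–O bond breaks homolytically, giving a tertiary radical at C10 that is not conjugated and sits in a chair ring B. The closest known reaction is the titanium-catalysed dehydroxylative conjugate addition of tertiary alcohols to activated alkenes, and the ring closure copies the second ring closure of radical polyene cyclisations. Ring A closes 6-endo-trig: the radical attacks C1, the terminal β-carbon of the vinyl ketone, and the α-keto radical at C2 is reduced to the titanium enolate and protonated. C10 is the only new stereocenter; with the C5 chain and the C9 vinyl group both equatorial, the chair-like transition state should make the new C1–C10 bond equatorial and leave the methyl axial, which is the trans ring fusion (methyl anti to H5). The step needs chemoselection for the tertiary over the secondary hydroxyl (only the tertiary C–O bond homolyses) and attack at C1 rather than C2 (enone polarity); because the radical is planar, the configuration of the C10 carbinol does not matter.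

Step 10
Reactants: 13 (4aS,5R,8aR)-5-ethenyl-6-hydroxy-1,1,4a-trimethyloctahydronaphthalen-2(1H)-one
Product: 15 (1R,4aS,8aS)-1-ethenyl-5,5,8a-trimethyldecahydronaphthalen-2-ol (both C8 carbinol epimers), via hydrazone 14 (not isolated)
Conditions: N2H4·H2O, KOH, diethylene glycol, 130 to 200 °C
Reagents that add atoms: none
Why: Wolff–Kishner reduction, well known for hindered 3-oxo-4,4-dimethyl decalins; it removes the helper carbonyl while the alcohol and the vinyl group should be inert to hot base.

Step 11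
Reactants: 16 ethyl 3-oxobutanoate
Product: 17 ethyl (2E)-3-{[(trifluoromethyl)sulfonyl]oxy}but-2-enoate
Conditions: Tf2O, aq. Me4NOH, hexanes, 5 °C
Reagents that add atoms: trifluoromethanesulfonic anhydride O=S(=O)(OS(=O)(=O)C(F)(F)F)C(F)(F)F
Why: Enol triflate formation from a β-keto ester; the non-chelated ammonium enolate should give the (E) isomer, which fixes the later C13=C14 geometry.

Step 12
Reactants: 17 ethyl (2E)-3-{[(trifluoromethyl)sulfonyl]oxy}but-2-enoate
Product: 18 (2E)-4-hydroxybut-2-en-2-yl trifluoromethanesulfonate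
Conditions: DIBAL-H (2.2 equiv), CH2Cl2, −78 °C; Rochelle salt
Reagents that add atoms: none
Why: 1,2-Reduction of the enoate to the allylic alcohol; the alkenyl triflate and the double-bond geometry should be kept at low temperature.

Step 13
Reactants: 18 (2E)-4-hydroxybut-2-en-2-yl trifluoromethanesulfonate
Product: 19 (2E)-4-{[tert-butyl(dimethyl)silyl]oxy}but-2-en-2-yl trifluoromethanesulfonate
Conditions: TBSCl, imidazole, DMF, 0 °C
Reagents that add atoms: tert-butyl(chloro)dimethylsilane CC(C)(C)[Si](C)(C)Cl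
Why: Silylation of a primary alcohol; the silyl ether carries C15–O through the ketone, enolate and palladium chemistry that follows.

Step 14
Reactants: 15 (1R,4aS,8aS)-1-ethenyl-5,5,8a-trimethyldecahydronaphthalen-2-ol; 19 (2E)-4-{[tert-butyl(dimethyl)silyl]oxy}but-2-en-2-yl trifluoromethanesulfonate
Product: 21 (1R,4aS,8aS)-1-[(3E)-5-{[tert-butyl(dimethyl)silyl]oxy}-3-methylpent-3-en-1-yl]-5,5,8a-trimethyldecahydronaphthalen-2-ol (both C8 carbinol epimers), via B-alkyl-9-BBN adduct 20 (not isolated)
Conditions: 9-BBN (2.2 equiv), THF, rt; then 19, Pd(dppf)Cl2 (5 mol %), AsPh3, aq. K3PO4, DMF, rt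
Reagents that add atoms: none
Why: 9-BBN adds to the terminal carbon of the monosubstituted alkene, and the B-alkyl Suzuki–Miyaura coupling with the (E)-alkenyl triflate should form C12–C13 with retention of the alkene geometry.

Step 15
Reactants: 21 (1R,4aS,8aS)-1-[(3E)-5-{[tert-butyl(dimethyl)silyl]oxy}-3-methylpent-3-en-1-yl]-5,5,8a-trimethyldecahydronaphthalen-2-ol
Product: 22 (1R,4aS,8aS)-1-[(3E)-5-{[tert-butyl(dimethyl)silyl]oxy}-3-methylpent-3-en-1-yl]-5,5,8a-trimethyloctahydronaphthalen-2(1H)-one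
Conditions: Dess–Martin periodinane, NaHCO3, CH2Cl2, rt
Reagents that add atoms: none
Why: Dess–Martin oxidation; both carbinol epimers give the same ketone, and C9, now enolisable, keeps the equatorial side chain, which is also the thermodynamic arrangement.

Step 16
Reactants: 22 (1R,4aS,8aS)-1-[(3E)-5-{[tert-butyl(dimethyl)silyl]oxy}-3-methylpent-3-en-1-yl]-5,5,8a-trimethyloctahydronaphthalen-2(1H)-one
Product: 23 (1R,4aS,8aS)-1-[(3E)-5-{[tert-butyl(dimethyl)silyl]oxy}-3-methylpent-3-en-1-yl]-5,5,8a-trimethyl-1,4,4a,5,6,7,8,8a-octahydronaphthalen-2-yl trifluoromethanesulfonate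
Conditions: KHMDS, THF, −78 °C; PhNTf2
Reagents that add atoms: N-phenyl-bis(trifluoromethanesulfonimide) O=S(=O)(N(c1ccccc1)S(=O)(=O)C(F)(F)F)C(F)(F)F
Why: Kinetic deprotonation should take the less hindered C7 methylene rather than the C9 methine, and O-triflation fixes the C7=C8 enol triflate.

Step 17
Reactants: 23 (1R,4aS,8aS)-1-[(3E)-5-{[tert-butyl(dimethyl)silyl]oxy}-3-methylpent-3-en-1-yl]-5,5,8a-trimethyl-1,4,4a,5,6,7,8,8a-octahydronaphthalen-2-yl trifluoromethanesulfonate
Product: 24 (1R,4aS,8aS)-1-[(3E)-5-{[tert-butyl(dimethyl)silyl]oxy}-3-methylpent-3-en-1-yl]-5,5,8a-trimethyl-1,4,4a,5,6,7,8,8a-octahydronaphthalene-2-carboxylic acid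
Conditions: Pd(OAc)2 (5 mol %), dppf, CO (1 atm), Et3N, DMF–H2O, 60 °C; dilute acid
Reagents that add atoms: carbon monoxide [C-]#[O+]; water O
Why: Palladium-catalysed hydroxycarbonylation of the alkenyl triflate puts the carboxyl carbon on C8 and leaves the C7=C8 double bond in place.

Step 18
Reactants: 24 (1R,4aS,8aS)-1-[(3E)-5-{[tert-butyl(dimethyl)silyl]oxy}-3-methylpent-3-en-1-yl]-5,5,8a-trimethyl-1,4,4a,5,6,7,8,8a-octahydronaphthalene-2-carboxylic acid
Product: 25 (1R,4aS,8aS)-1-[(3E)-5-hydroxy-3-methylpent-3-en-1-yl]-5,5,8a-trimethyl-1,4,4a,5,6,7,8,8a-octahydronaphthalene-2-carboxylic acid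
Conditions: TBAF, THF, rt; aq. NH4Cl
Reagents that add atoms: none
Why: Fluoride cleaves the primary allylic silyl ether; the carboxylate and both alkenes should be inert.

Step 19
Reactants: 25 (1R,4aS,8aS)-1-[(3E)-5-hydroxy-3-methylpent-3-en-1-yl]-5,5,8a-trimethyl-1,4,4a,5,6,7,8,8a-octahydronaphthalene-2-carboxylic acid
Product: 27 (1R,4aS,8aS)-5,5,8a-trimethyl-1-{(3E)-3-methyl-5-[(2-methylpropanoyl)oxy]pent-3-en-1-yl}-1,4,4a,5,6,7,8,8a-octahydronaphthalene-2-carboxylic acid, via mixed anhydride 26 (not isolated)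
Conditions: (i-PrCO)2O (3 equiv), pyridine, DMAP (cat.), CH2Cl2, 0 °C to rt; then THF/aq. NaHCO3; dilute acid
Reagents that add atoms: 2-methylpropanoic anhydride CC(C)C(=O)OC(=O)C(C)C
Why: Acylation of the primary allylic alcohol; the carboxyl group is turned in passing into a mixed anhydride, which the bicarbonate step should hydrolyse at the less hindered isobutyryl carbonyl.

**Compound list**

1 | 2-methylcyclohex-2-en-1-one | CC1=CCCCC1=O | starting material
2 | (1S)-2-methylcyclohex-2-en-1-ol | O[C@H]1CCCC=C1C | intermediate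
3 | (1S)-2-methylcyclohex-2-en-1-yl 2-methylpropanoate | CC(C)C(=O)O[C@H]1CCCC=C1C | intermediate
4 | trimethylsilyl ketene acetal of 3 | CC(C)=C(O[Si](C)(C)C)O[C@H]1CCCC=C1C | intermediate
5 | trimethylsilyl 2-methyl-2-[(1R)-2-methylcyclohex-2-en-1-yl]propanoate | CC1=CCCC[C@H]1C(C)(C)C(=O)O[Si](C)(C)C | intermediate
6 | 2-methyl-2-[(1R)-2-methylcyclohex-2-en-1-yl]propanoic acid | CC1=CCCC[C@H]1C(C)(C)C(=O)O | intermediate
7 | 2-methyl-2-[(1R)-2-methylcyclohex-2-en-1-yl]propanoyl chloride | CC1=CCCC[C@H]1C(C)(C)C(Cl)=O | intermediate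
8 | N-methoxy-N,2-dimethyl-2-[(1R)-2-methylcyclohex-2-en-1-yl]propanamide | CC1=CCCC[C@H]1C(C)(C)C(=O)N(C)OC | intermediate
9 | N-methoxy-N,2-dimethyl-2-[(1R)-2-methyl-4-oxocyclohex-2-en-1-yl]propanamide | CC1=CC(=O)CC[C@H]1C(C)(C)C(=O)N(C)OC | intermediate
10 | N-methoxy-N,2-dimethyl-2-[(1S,2S,6S)-1-methyl-5-oxo-7-oxabicyclo[4.1.0]heptan-2-yl]propanamide | C[C@@]12O[C@@H]1C(=O)CC[C@H]2C(C)(C)C(=O)N(C)OC | intermediate
11 | 2-[(1S,2S,6R)-5-hydroxy-1-methyl-7-oxabicyclo[4.1.0]heptan-2-yl]-N-methoxy-N,2-dimethylpropanamide (both carbinol epimers) | C[C@@]12O[C@@H]1C(O)CC[C@H]2C(C)(C)C(=O)N(C)OC | intermediate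
12 | 4-[(1S,2S,3S)-3-ethenyl-2,4-dihydroxy-2-methylcyclohexyl]-4-methylpent-1-en-3-one (both C-4 carbinol epimers) | C=C[C@H]1C(O)CC[C@@H](C(C)(C)C(=O)C=C)[C@]1(C)O | intermediate
13 | (4aS,5R,8aR)-5-ethenyl-6-hydroxy-1,1,4a-trimethyloctahydronaphthalen-2(1H)-one (both C-6 epimers) | C=C[C@H]1C(O)CC[C@H]2C(C)(C)C(=O)CC[C@]12C | intermediate
14 | hydrazone of 13 | C=C[C@H]1C(O)CC[C@H]2C(C)(C)C(=NN)CC[C@]12C | intermediate
15 | (1R,4aS,8aS)-1-ethenyl-5,5,8a-trimethyldecahydronaphthalen-2-ol (both C-2 epimers) | C=C[C@H]1C(O)CC[C@H]2C(C)(C)CCC[C@]12C | intermediate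
16 | ethyl 3-oxobutanoate | CCOC(=O)CC(C)=O | starting material
17 | ethyl (2E)-3-{[(trifluoromethyl)sulfonyl]oxy}but-2-enoate | C/C(OS(=O)(=O)C(F)(F)F)=C\C(=O)OCC | intermediate
18 | (2E)-4-hydroxybut-2-en-2-yl trifluoromethanesulfonate | C/C(OS(=O)(=O)C(F)(F)F)=C\CO | intermediate
19 | (2E)-4-{[tert-butyl(dimethyl)silyl]oxy}but-2-en-2-yl trifluoromethanesulfonate | C/C(OS(=O)(=O)C(F)(F)F)=C\CO[Si](C)(C)C(C)(C)C | intermediate
20 | B-alkyl-9-borabicyclo[3.3.1]nonane adduct of 15 | C1CCC2CCCC1B2CC[C@H]3C(O)CC[C@H]4C(C)(C)CCC[C@]34C | intermediate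
21 | (1R,4aS,8aS)-1-[(3E)-5-{[tert-butyl(dimethyl)silyl]oxy}-3-methylpent-3-en-1-yl]-5,5,8a-trimethyldecahydronaphthalen-2-ol (both C-2 epimers) | C/C(=C\CO[Si](C)(C)C(C)(C)C)CC[C@H]1C(O)CC[C@H]2C(C)(C)CCC[C@]12C | intermediate
22 | (1R,4aS,8aS)-1-[(3E)-5-{[tert-butyl(dimethyl)silyl]oxy}-3-methylpent-3-en-1-yl]-5,5,8a-trimethyloctahydronaphthalen-2(1H)-one | C/C(=C\CO[Si](C)(C)C(C)(C)C)CC[C@H]1C(=O)CC[C@H]2C(C)(C)CCC[C@]12C | intermediate
23 | (1R,4aS,8aS)-1-[(3E)-5-{[tert-butyl(dimethyl)silyl]oxy}-3-methylpent-3-en-1-yl]-5,5,8a-trimethyl-1,4,4a,5,6,7,8,8a-octahydronaphthalen-2-yl trifluoromethanesulfonate | C/C(=C\CO[Si](C)(C)C(C)(C)C)CC[C@H]1C(OS(=O)(=O)C(F)(F)F)=CC[C@H]2C(C)(C)CCC[C@]12C | intermediate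
24 | (1R,4aS,8aS)-1-[(3E)-5-{[tert-butyl(dimethyl)silyl]oxy}-3-methylpent-3-en-1-yl]-5,5,8a-trimethyl-1,4,4a,5,6,7,8,8a-octahydronaphthalene-2-carboxylic acid | C/C(=C\CO[Si](C)(C)C(C)(C)C)CC[C@H]1C(C(=O)O)=CC[C@H]2C(C)(C)CCC[C@]12C | intermediate
25 | (1R,4aS,8aS)-1-[(3E)-5-hydroxy-3-methylpent-3-en-1-yl]-5,5,8a-trimethyl-1,4,4a,5,6,7,8,8a-octahydronaphthalene-2-carboxylic acid | C/C(=C\CO)CC[C@H]1C(C(=O)O)=CC[C@H]2C(C)(C)CCC[C@]12C | intermediate
26 | mixed carboxylic 2-methylpropanoic anhydride of 27 | C/C(=C\COC(=O)C(C)C)CC[C@H]1C(C(=O)OC(=O)C(C)C)=CC[C@H]2C(C)(C)CCC[C@]12C | intermediate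
27 | (1R,4aS,8aS)-5,5,8a-trimethyl-1-{(3E)-3-methyl-5-[(2-methylpropanoyl)oxy]pent-3-en-1-yl}-1,4,4a,5,6,7,8,8a-octahydronaphthalene-2-carboxylic acid | C/C(=C\COC(=O)C(C)C)CC[C@H]1C(C(=O)O)=CC[C@H]2C(C)(C)CCC[C@]12C | target

**Step count and risks**

Total step count: 19. Longest linear sequence: 16 (steps 1–10 and 14–19); steps 11–13 make the coupling partner 19.

Steps most likely to fail:

1. Step 9 (key step). The C10 radical may be reduced or may eliminate before it cyclises, low-valent titanium may consume the enone, or the hydroxy ketone may sit as its cyclic hemiketal and fail to ionise; closure through an axial tether would give the cis ring fusion. Fallback (fragmentation of a redox-active ester under photoredox catalysis instead of Ti–O homolysis): from 12, the secondary hydroxyl is silylated (Et3SiCl, imidazole) to the triethylsilyl ether F1. The tertiary alcohol is then acylated with oxalyl chloride followed by N-hydroxyphthalimide to give the tert-alkyl N-phthalimidoyl oxalate F2. Visible light with Ru(bpy)3(PF6)2 and a Hantzsch ester should generate the same C10 radical, which closes to the silylated decalone F3; dilute HCl in methanol returns the route at 13.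

2. Step 8. Regiocontrol of the epoxide opening may be lost (alkoxide-assisted migration of the epoxide, attack at the wrong carbon), or the amide may react before the copper-mediated opening when both events share one pot. Fallback (Lewis-acid-mediated alkynylation of the protected epoxide and semihydrogenation, with the amide converted separately): from 11, silylation (TBSOTf, 2,6-lutidine) gives the silyl ether F4. Lithium (trimethylsilyl)acetylide with BF3·OEt2 at −78 °C should open the epoxide at C9 to the alkynyl carbinol F5. TBAF removes both silyl groups to give the ethynyl diol F6, and Lindlar hydrogenation gives the vinyl diol F7. Vinylmagnesium bromide then converts the amide and returns the route at 12.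

3. Step 6. Alkaline peroxide may epimerise the γ-carbon C5 through the dienolate, which would erode the enantiomeric purity, and attack at the hindered β-carbon may be slow. Fallback (reduce first, then hydroxyl-directed electrophilic epoxidation under neutral conditions): from 9, NaBH4/CeCl3 gives the allylic alcohols, of which the trans epimer F8 is taken on. VO(acac)2/t-BuOOH should epoxidise syn to the hydroxyl, that is anti to the C5 substituent, and returns the route at 11 as one of its carbinol epimers.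

**Further compounds**

F1 | step 9 | 4-[(1S,2S,3S)-3-ethenyl-2-hydroxy-2-methyl-4-(triethylsilyloxy)cyclohexyl]-4-methylpent-1-en-3-one | C=C[C@H]1C(O[Si](CC)(CC)CC)CC[C@@H](C(C)(C)C(=O)C=C)[C@]1(C)O
F2 | step 9 | tertiary N-phthalimidoyl oxalate of F1 | C=C[C@H]1C(O[Si](CC)(CC)CC)CC[C@@H](C(C)(C)C(=O)C=C)[C@]1(C)OC(=O)C(=O)ON1C(=O)c2ccccc2C1=O
F3 | step 9 | (4aS,5R,8aR)-5-ethenyl-1,1,4a-trimethyl-6-(triethylsilyloxy)octahydronaphthalen-2(1H)-one | C=C[C@H]1C(O[Si](CC)(CC)CC)CC[C@H]2C(C)(C)C(=O)CC[C@]12C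
F4 | step 8 | tert-butyldimethylsilyl ether of 11 | C[C@@]12O[C@@H]1C(O[Si](C)(C)C(C)(C)C)CC[C@H]2C(C)(C)C(=O)N(C)OC
F5 | step 8 | 2-{(1S,2S,3S)-4-[tert-butyl(dimethyl)silyl]oxy-2-hydroxy-2-methyl-3-[(trimethylsilyl)ethynyl]cyclohexyl}-N-methoxy-N,2-dimethylpropanamide | C[Si](C)(C)C#C[C@H]1C(O[Si](C)(C)C(C)(C)C)CC[C@@H](C(C)(C)C(=O)N(C)OC)[C@]1(C)O
F6 | step 8 | 2-[(1S,2S,3S)-3-ethynyl-2,4-dihydroxy-2-methylcyclohexyl]-N-methoxy-N,2-dimethylpropanamide | C#C[C@H]1C(O)CC[C@@H](C(C)(C)C(=O)N(C)OC)[C@]1(C)O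
F7 | step 8 | 2-[(1S,2S,3S)-3-ethenyl-2,4-dihydroxy-2-methylcyclohexyl]-N-methoxy-N,2-dimethylpropanamide | C=C[C@H]1C(O)CC[C@@H](C(C)(C)C(=O)N(C)OC)[C@]1(C)O
F8 | step 6 | N-methoxy-N,2-dimethyl-2-[(1R,4R)-4-hydroxy-2-methylcyclohex-2-en-1-yl]propanamide | CC1=C[C@H](O)CC[C@H]1C(C)(C)C(=O)N(C)OC
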